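**Retrosynthetic overview**
- Side chain: cut C12–C13 (Stille) into an (E)-vinylstannane made from a C9 ethynyl group and a glyceraldehyde-derived 2-bromoallyl acetonide.
- Ring B stereocentres: the C7 alcohol comes from reducing a ketone; 5α-H, 6α-OH, 8α-OH and 9α-H all come from one twofold HAT reductive α-hydroxylation of a cross-conjugated dienone.
- Ring A is closed last (C4–C5) by a radical cyclisation of a homoprenyl chain onto that dienone, keeping C5 sp2.
- Ring B is formed first, carved out of 2-methoxy-3-methylbenzoic acid by an auxiliary-controlled Birch reduction–alkylation that sets C10 (carboxyl carbon → angular methyl, OMe → C9 handle, ring CH2 → C7 ketone).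
- The acid comes from 2-methylanisole by ortho-lithiation and carboxylation.

Both enantiomers of auxiliary 4 are commercial; the route is written for the one that gives (1R)-9.

**Step 1**
Reactants: 1 2-methylanisole
Product: 3 2-methoxy-3-methylbenzoic acid, via (2-methoxy-3-methylphenyl)lithium 2 (not isolated)
Conditions: n-BuLi, TMEDA, Et2O, 0 → 23 °C; CO2, −78 °C; 2 M HCl
Reagents that add atoms: carbon dioxide, O=C=O
Why: Directed ortho-metalation (the methoxy group steers lithiation to its only free ortho position) followed by carboxylation of the aryllithium; no stereocentre is formed.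

**Step 2**
Reactants: 3 2-methoxy-3-methylbenzoic acid; 4 2-(methoxymethyl)pyrrolidine (enantiomer chosen for (1R)-9)
Product: 6 (2-methoxy-3-methylphenyl)[2-(methoxymethyl)pyrrolidin-1-yl]methanone, via acid chloride 5 (not isolated)
Conditions: (COCl)2, DMF (cat.), CH2Cl2, 0 → 23 °C; then 4, Et3N, CH2Cl2, 0 °C
Reagents that add atoms: none
Why: Acyl chloride formation and amine acylation (nucleophilic acyl substitution) attach the prolinol-ether auxiliary, whose stereocentre is untouched.

**Step 3**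
Reactants: 6 (2-methoxy-3-methylphenyl)[2-(methoxymethyl)pyrrolidin-1-yl]methanone; 7 5-bromo-2-methylpent-2-ene
Product: 9 [(1R)-2-methoxy-3-methyl-1-(4-methylpent-3-en-1-yl)cyclohexa-2,5-dien-1-yl][2-(methoxymethyl)pyrrolidin-1-yl]methanone, via potassium amide enolate 8 (not isolated)
Conditions: K (2.2 equiv), t-BuOH (1 equiv), NH3(l)–THF, −78 °C; then 7, −78 → −33 °C; NH4Cl
Reagents that add atoms: none
Why: Schultz asymmetric Birch reduction–alkylation: the potassium amide enolate, held by chelation to the ortho-methoxy group and the auxiliary ether, is alkylated on its open face, which dearomatizes the ring and sets the quaternary carbon (R) with the usual dr of at least 95:5.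

**Step 4**
Reactants: 9 [(1R)-2-methoxy-3-methyl-1-(4-methylpent-3-en-1-yl)cyclohexa-2,5-dien-1-yl][2-(methoxymethyl)pyrrolidin-1-yl]methanone
Product: 10 (1R)-2-methoxy-3-methyl-1-(4-methylpent-3-en-1-yl)cyclohexa-2,5-diene-1-carbaldehyde
Conditions: Cp2Zr(H)Cl (2 equiv), THF, 23 °C; aq. NaHCO3
Reagents that add atoms: none
Why: Georg's Schwartz-reagent reduction of a tertiary amide stops at the zirconated hemiaminal, which collapses to the aldehyde on work-up; the quaternary centre has no α-hydrogen and cannot epimerize.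

**Step 5**
Reactants: 10 (1R)-2-methoxy-3-methyl-1-(4-methylpent-3-en-1-yl)cyclohexa-2,5-diene-1-carbaldehyde
Product: 13 (2S)-2,6-dimethyl-2-(4-methylpent-3-en-1-yl)cyclohex-3-en-1-one, via hydrazone 11 (not isolated), via methyl enol ether 12 (not isolated)
Conditions: N2H4·H2O, EtOH, 70 °C; KOt-Bu, DMSO, 23 °C; then 1 M HCl–THF, 0 → 23 °C
Reagents that add atoms: water, O
Why: Wolff–Kishner reduction (Cram's room-temperature variant on the preformed hydrazone) turns the neopentyl aldehyde into the methyl group, and the acidic work-up hydrolyses the methyl enol ether to the ketone; the new methine centre next to the carbonyl forms as a mixture and is erased in step 6.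

**Step 6**
Reactants: 13 (2S)-2,6-dimethyl-2-(4-methylpent-3-en-1-yl)cyclohex-3-en-1-one
Product: 15 (6S)-2,6-dimethyl-6-(4-methylpent-3-en-1-yl)cyclohexa-1,4-dien-1-yl trifluoromethanesulfonate, via potassium enolate 14 (not isolated)
Conditions: KN(SiMe3)2, THF, −78 °C; PhNTf2, −78 → 0 °C; aq. NH4Cl
Reagents that add atoms: N-phenylbis(trifluoromethanesulfonimide), O=S(=O)(N(c1ccccc1)S(=O)(=O)C(F)(F)F)C(F)(F)F
Why: Enolate O-triflation; the ketone can enolize only toward the methyl-bearing carbon because the other α-carbon is quaternary, so a single tetrasubstituted enol triflate forms.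

**Step 7**
Reactants: 15 (6S)-2,6-dimethyl-6-(4-methylpent-3-en-1-yl)cyclohexa-1,4-dien-1-yl trifluoromethanesulfonate; 16 ethynyltrimethylsilane
Product: 17 {[(6S)-2,6-dimethyl-6-(4-methylpent-3-en-1-yl)cyclohexa-1,4-dien-1-yl]ethynyl}trimethylsilane
Conditions: Pd(PPh3)4 (5 mol %), CuI (10 mol %), Et3N, DMF, 40 °C
Reagents that add atoms: none
Why: Sonogashira coupling of the vinyl triflate with the terminal alkyne; no stereocentre is touched.

**Step 8**
Reactants: 17 {[(6S)-2,6-dimethyl-6-(4-methylpent-3-en-1-yl)cyclohexa-1,4-dien-1-yl]ethynyl}trimethylsilane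
Product: 18 (4S)-2,4-dimethyl-4-(4-methylpent-3-en-1-yl)-3-[(trimethylsilyl)ethynyl]cyclohexa-2,5-dien-1-one
Conditions: t-BuOOH (70 % aq., 5 equiv), Rh2(C6H10NO)4 [dirhodium tetracaprolactamate] (1 mol %), CH2Cl2, 23 °C
Reagents that add atoms: tert-butyl hydroperoxide, CC(C)(C)OO
Why: Allylic C–H oxidation is selective for the only doubly allylic CH2 and gives the cross-conjugated dienone, as in Schultz's oxidations of Birch dienes.

**Step 9**
Reactants: 18 (4S)-2,4-dimethyl-4-(4-methylpent-3-en-1-yl)-3-[(trimethylsilyl)ethynyl]cyclohexa-2,5-dien-1-one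
Product: 19 (4aS)-3,4a,8,8-tetramethyl-4-[(trimethylsilyl)ethynyl]-5,6,7,8-tetrahydronaphthalen-2(4aH)-one
Conditions: CoCl(C32H46N2O2) [chloro cobalt complex of N,N′-bis(3,5-di-tert-butylsalicylidene)ethylenediamine] (5 mol %), PhSiH3 (10 mol %), benzene, 23 °C
Reagents that add atoms: none
Why: Proposed new method: cobalt hydride transfers a hydrogen atom to the trisubstituted side-chain alkene, the tertiary radical adds 6-exo to the unsubstituted enone β-carbon (the other β-carbon is fully substituted), and the resulting α-keto radical has a single β-hydrogen that is returned to divalent cobalt, so the enone is regenerated with ring A closed and the ring-fusion carbon still sp2 (no stereocentre set here); the closest known reactions are Shenvi's Co(salen)-catalysed MHAT cycloisomerisation of dienes and Baran's iron-mediated MHAT Giese cyclisations.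

**Step 10**
Reactants: 19 (4aS)-3,4a,8,8-tetramethyl-4-[(trimethylsilyl)ethynyl]-5,6,7,8-tetrahydronaphthalen-2(4aH)-one
Product: 21 (1R,3S,4S,4aS,8aS)-1,3-dihydroxy-3,4a,8,8-tetramethyl-4-[(trimethylsilyl)ethynyl]octahydronaphthalen-2(1H)-one, via bis-hydroperoxide 20 (not isolated)
Conditions: Mn(C11H19O2)3 [Mn(dpm)3] (20 mol %), PhSiH3 (4 equiv), O2 (1 atm), i-PrOH–CH2Cl2, 0 → 23 °C; then P(OEt)3
Reagents that add atoms: dioxygen, O=O
Why: Mukaiyama–Magnus reductive α-hydroxylation (MHAT then O2 trapping) on both enone units: hydrogen atoms go to C-4 and C-8a and dioxygen to the two α-keto radicals from the face opposite the angular methyl group, which sets the trans ring fusion, the equatorial alkynyl group and both equatorial hydroxyls in one operation, and P(OEt)3 reduces the hydroperoxides.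

**Step 11**
Reactants: 21 (1R,3S,4S,4aS,8aS)-1,3-dihydroxy-3,4a,8,8-tetramethyl-4-[(trimethylsilyl)ethynyl]octahydronaphthalen-2(1H)-one
Product: 23 (1R,2S,3S,4R,4aS,8aS)-4-ethynyl-3,4a,8,8-tetramethyldecahydronaphthalene-1,2,3-triol, via silylalkyne triol 22 (not isolated)
Conditions: NaBH4, MeOH, −20 °C; then K2CO3, 23 °C
Reagents that add atoms: none
Why: Ketone reduction by axial hydride attack from the face opposite the axial methyl groups gives the equatorial (2S) alcohol, and K2CO3 in methanol then removes the alkynyl silyl group (protodesilylation).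

**Step 12**
Reactants: 24 (4S)-2,2-dimethyl-1,3-dioxolane-4-carbaldehyde
Product: 25 (4R)-4-ethynyl-2,2-dimethyl-1,3-dioxolane
Conditions: dimethyl (1-diazo-2-oxopropyl)phosphonate, K2CO3, MeOH, 0 → 23 °C
Reagents that add atoms: dimethyl (1-diazo-2-oxopropyl)phosphonate, COP(=O)(OC)C(=[N+]=[N-])C(C)=O
Why: Ohira–Bestmann (Seyferth–Gilbert) homologation converts the aldehyde into the terminal alkyne under mild base without epimerizing the α-alkoxy centre.

**Step 13**
Reactants: 25 (4R)-4-ethynyl-2,2-dimethyl-1,3-dioxolane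
Product: 27 (4S)-4-(1-bromoethenyl)-2,2-dimethyl-1,3-dioxolane, via bromoalkenylborane 26 (not isolated)
Conditions: B-bromo-9-BBN, CH2Cl2, 0 °C; then AcOH
Reagents that add atoms: B-bromo-9-borabicyclo[3.3.1]nonane, BrB1C2CCCC1CCC2
Why: syn-Bromoboration places boron on the terminal and bromine on the internal alkyne carbon, and protodeboronation with acetic acid leaves the 2-bromo-1-alkene; the stereocentre is untouched.

**Step 14**
Reactants: 23 (1R,2S,3S,4R,4aS,8aS)-4-ethynyl-3,4a,8,8-tetramethyldecahydronaphthalene-1,2,3-triol; 27 (4S)-4-(1-bromoethenyl)-2,2-dimethyl-1,3-dioxolane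
Product: 29 (1R,2S,3S,4R,4aS,8aS)-4-{(1E)-3-[(4R)-2,2-dimethyl-1,3-dioxolan-4-yl]buta-1,3-dien-1-yl}-3,4a,8,8-tetramethyldecahydronaphthalene-1,2,3-triol, via vinylstannane 28 (not isolated)
Conditions: Bu3SnH, PdCl2(PPh3)2 (3 mol %), THF, 0 °C; then 27, Pd2(dba)3 (5 mol %), AsPh3, CuI, DMF, 50 °C
Reagents that add atoms: none
Why: Pd-catalysed syn-hydrostannylation gives the (E)-vinylstannane with tin on the terminal carbon, and the Stille coupling with the vinyl bromide proceeds with retention to give the (E)-diene.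

**Step 15**
Reactants: 29 (1R,2S,3S,4R,4aS,8aS)-4-{(1E)-3-[(4R)-2,2-dimethyl-1,3-dioxolan-4-yl]buta-1,3-dien-1-yl}-3,4a,8,8-tetramethyldecahydronaphthalene-1,2,3-triol
Product: 30 (1R,2S,3S,4R,4aS,8aS)-4-[(1E,4R)-4,5-dihydroxy-3-methylidenepent-1-en-1-yl]-3,4a,8,8-tetramethyldecahydronaphthalene-1,2,3-triol
Conditions: AcOH–H2O (4:1), 40 °C
Reagents that add atoms: none
Why: Acid-catalysed acetal hydrolysis frees the 1,2-diol without affecting the other stereocentres.

**Compound list**
1 | 2-methylanisole (1-methoxy-2-methylbenzene) | COc1ccccc1C | starting material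
2 | (2-methoxy-3-methylphenyl)lithium | [Li]c1cccc(C)c1OC | intermediate
3 | 2-methoxy-3-methylbenzoic acid | COc1c(C)cccc1C(=O)O | intermediate
4 | 2-(methoxymethyl)pyrrolidine (one enantiomer; the SMILES of 4, 6, 8 and 9 omit its configuration) | COCC1CCCN1 | starting material
5 | 2-methoxy-3-methylbenzoyl chloride | COc1c(C)cccc1C(Cl)=O | intermediate
6 | (2-methoxy-3-methylphenyl)[2-(methoxymethyl)pyrrolidin-1-yl]methanone | COCC1CCCN1C(=O)c1cccc(C)c1OC | intermediate
7 | 5-bromo-2-methylpent-2-ene | CC(C)=CCCBr | starting material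
8 | potassium (2-methoxy-3-methylcyclohexa-2,5-dien-1-ylidene)[2-(methoxymethyl)pyrrolidin-1-yl]methanolate (amide enolate) | [K+].[O-]C(N1CCCC1COC)=C1C=CCC(C)=C1OC | intermediate
9 | [(1R)-2-methoxy-3-methyl-1-(4-methylpent-3-en-1-yl)cyclohexa-2,5-dien-1-yl][2-(methoxymethyl)pyrrolidin-1-yl]methanone | COCC1CCCN1C(=O)[C@]2(CCC=C(C)C)C=CCC(C)=C2OC | intermediate
10 | (1R)-2-methoxy-3-methyl-1-(4-methylpent-3-en-1-yl)cyclohexa-2,5-diene-1-carbaldehyde | O=C[C@]1(CCC=C(C)C)C=CCC(C)=C1OC | intermediate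
11 | hydrazone (CH=N–NH2) of aldehyde 10, quaternary carbon as in 10 | NN=C[C@]1(CCC=C(C)C)C=CCC(C)=C1OC | intermediate
12 | (6S)-1-methoxy-2,6-dimethyl-6-(4-methylpent-3-en-1-yl)cyclohexa-1,4-diene | C[C@]1(CCC=C(C)C)C=CCC(C)=C1OC | intermediate
13 | (2S)-2,6-dimethyl-2-(4-methylpent-3-en-1-yl)cyclohex-3-en-1-one (both C-6 epimers) | C[C@]1(CCC=C(C)C)C=CCC(C)C1=O | intermediate
14 | potassium (6S)-2,6-dimethyl-6-(4-methylpent-3-en-1-yl)cyclohexa-1,4-dien-1-olate | C[C@]1(CCC=C(C)C)C=CCC(C)=C1[O-].[K+] | intermediate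
15 | (6S)-2,6-dimethyl-6-(4-methylpent-3-en-1-yl)cyclohexa-1,4-dien-1-yl trifluoromethanesulfonate | C[C@]1(CCC=C(C)C)C=CCC(C)=C1OS(=O)(=O)C(F)(F)F | intermediate
16 | ethynyltrimethylsilane | C#C[Si](C)(C)C | starting material
17 | {[(6S)-2,6-dimethyl-6-(4-methylpent-3-en-1-yl)cyclohexa-1,4-dien-1-yl]ethynyl}trimethylsilane | C[C@]1(CCC=C(C)C)C=CCC(C)=C1C#C[Si](C)(C)C | intermediate
18 | (4S)-2,4-dimethyl-4-(4-methylpent-3-en-1-yl)-3-[(trimethylsilyl)ethynyl]cyclohexa-2,5-dien-1-one | C[C@]1(CCC=C(C)C)C=CC(=O)C(C)=C1C#C[Si](C)(C)C | intermediate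
19 | (4aS)-3,4a,8,8-tetramethyl-4-[(trimethylsilyl)ethynyl]-5,6,7,8-tetrahydronaphthalen-2(4aH)-one | C[C@]12CCCC(C)(C)C1=CC(=O)C(C)=C2C#C[Si](C)(C)C | intermediate
20 | (1R,3S,4S,4aS,8aS)-1,3-dihydroperoxy-3,4a,8,8-tetramethyl-4-[(trimethylsilyl)ethynyl]octahydronaphthalen-2(1H)-one (trans-fused; both OOH equatorial) | C[Si](C)(C)C#C[C@H]1[C@](C)(OO)C(=O)[C@H](OO)[C@H]2C(C)(C)CCC[C@@]21C | intermediate
21 | (1R,3S,4S,4aS,8aS)-1,3-dihydroxy-3,4a,8,8-tetramethyl-4-[(trimethylsilyl)ethynyl]octahydronaphthalen-2(1H)-one (trans-fused; both OH and the alkynyl group equatorial) | C[Si](C)(C)C#C[C@H]1[C@](C)(O)C(=O)[C@H](O)[C@H]2C(C)(C)CCC[C@@]21C | intermediate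
22 | (1R,2S,3S,4S,4aS,8aS)-3,4a,8,8-tetramethyl-4-[(trimethylsilyl)ethynyl]decahydronaphthalene-1,2,3-triol | C[Si](C)(C)C#C[C@H]1[C@](C)(O)[C@@H](O)[C@H](O)[C@H]2C(C)(C)CCC[C@@]21C | intermediate
23 | (1R,2S,3S,4R,4aS,8aS)-4-ethynyl-3,4a,8,8-tetramethyldecahydronaphthalene-1,2,3-triol | C#C[C@H]1[C@](C)(O)[C@@H](O)[C@H](O)[C@H]2C(C)(C)CCC[C@@]21C | intermediate
24 | (4S)-2,2-dimethyl-1,3-dioxolane-4-carbaldehyde (L-glyceraldehyde acetonide) | O=C[C@@H]1COC(C)(C)O1 | starting material
25 | (4R)-4-ethynyl-2,2-dimethyl-1,3-dioxolane | C#C[C@@H]1COC(C)(C)O1 | intermediate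
26 | 9-{(Z)-2-bromo-2-[(4S)-2,2-dimethyl-1,3-dioxolan-4-yl]ethenyl}-9-borabicyclo[3.3.1]nonane | Br/C([C@@H]1COC(C)(C)O1)=C\B1C2CCCC1CCC2 | intermediate
27 | (4S)-4-(1-bromoethenyl)-2,2-dimethyl-1,3-dioxolane | C=C(Br)[C@@H]1COC(C)(C)O1 | intermediate
28 | (1R,2S,3S,4R,4aS,8aS)-3,4a,8,8-tetramethyl-4-[(E)-2-(tributylstannyl)ethenyl]decahydronaphthalene-1,2,3-triol | CCCC[Sn](CCCC)(CCCC)/C=C/[C@H]1[C@](C)(O)[C@@H](O)[C@H](O)[C@H]2C(C)(C)CCC[C@@]21C | intermediate
29 | (1R,2S,3S,4R,4aS,8aS)-4-{(1E)-3-[(4R)-2,2-dimethyl-1,3-dioxolan-4-yl]buta-1,3-dien-1-yl}-3,4a,8,8-tetramethyldecahydronaphthalene-1,2,3-triol | C=C(/C=C/[C@H]1[C@](C)(O)[C@@H](O)[C@H](O)[C@H]2C(C)(C)CCC[C@@]21C)[C@@H]1COC(C)(C)O1 | intermediate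
30 | (1R,2S,3S,4R,4aS,8aS)-4-[(1E,4R)-4,5-dihydroxy-3-methylidenepent-1-en-1-yl]-3,4a,8,8-tetramethyldecahydronaphthalene-1,2,3-triol | C=C(/C=C/[C@H]1[C@](C)(O)[C@@H](O)[C@H](O)[C@H]2C(C)(C)CCC[C@@]21C)[C@@H](O)CO | target

**Step count**
Total: 15 steps. Longest linear sequence: 13 steps (steps 1–11, 14, 15); steps 12–13 make bromide 27.

**Steps most likely to fail**

Step 9. The α-keto radical may be reduced instead of losing hydrogen, or the catalyst may only isomerize the side-chain alkene. The fallback sets out from 18: a reductive Giese cyclisation (Fe(C5H7O2)3, PhSiH3, EtOH–ethylene glycol, 60 °C) gives the cis-fused ketone (4aS,8aR)-3,4a,8,8-tetramethyl-4-[(trimethylsilyl)ethynyl]-4a,5,6,7,8,8a-hexahydronaphthalen-2(1H)-one F1. Dehydrogenation with IBX (DMSO–fluorobenzene, 70 °C) can only form the one new C=C toward the ring-fusion carbon and comes back to the route at 19; the cis fusion of F1 does not matter because that carbon becomes sp2 again.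

Step 10. The second hydrogen-atom transfer, onto the ring-fusion carbon flanked by two quaternary centres, may be slow, and the tertiary α-ketol may rearrange or be over-reduced. The fallback sets out from 19 and replaces the radical oxygenation by enolate chemistry. HAT hydrogenation of both enone C=C bonds (Mn(C11H19O2)3, PhSiH3, t-BuOOH, i-PrOH) gives the trans-fused ketone (4S,4aS,8aS)-3,4a,8,8-tetramethyl-4-[(trimethylsilyl)ethynyl]octahydronaphthalen-2(1H)-one F2. Kinetic enolization at the CH2 (KN(SiMe3)2, −78 °C) and oxidation with 3-phenyl-2-(phenylsulfonyl)oxaziridine from the face opposite the angular methyl gives the hydroxy ketone (1R,4S,4aR,8aS)-1-hydroxy-3,4a,8,8-tetramethyl-4-[(trimethylsilyl)ethynyl]octahydronaphthalen-2(1H)-one F3. A second enolization toward the methyl-bearing carbon (2.2 equiv base) and the same oxidant comes back to the route at 21.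

Step 4. The amide sits on a quaternary carbon and may react sluggishly with Cp2Zr(H)Cl. The fallback sets out from 9: LiNH2BH3 (THF, 0 → 23 °C) reduces the amide fully to the primary alcohol [(1S)-2-methoxy-3-methyl-1-(4-methylpent-3-en-1-yl)cyclohexa-2,5-dien-1-yl]methanol F4 and releases the auxiliary. Dess–Martin periodinane buffered with NaHCO3 (CH2Cl2) then comes back to the route at 10.

**Further compounds**
F1 | step 9 | (4aS,8aR)-3,4a,8,8-tetramethyl-4-[(trimethylsilyl)ethynyl]-4a,5,6,7,8,8a-hexahydronaphthalen-2(1H)-one (cis-fused) | C[Si](C)(C)C#CC1=C(C)C(=O)C[C@@H]2C(C)(C)CCC[C@@]21C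
F2 | step 10 | (4S,4aS,8aS)-3,4a,8,8-tetramethyl-4-[(trimethylsilyl)ethynyl]octahydronaphthalen-2(1H)-one (trans-fused, C-3 epimers) | C[Si](C)(C)C#C[C@H]1C(C)C(=O)C[C@H]2C(C)(C)CCC[C@@]21C
F3 | step 10 | (1R,4S,4aR,8aS)-1-hydroxy-3,4a,8,8-tetramethyl-4-[(trimethylsilyl)ethynyl]octahydronaphthalen-2(1H)-one (C-3 epimers) | C[Si](C)(C)C#C[C@H]1C(C)C(=O)[C@H](O)[C@H]2C(C)(C)CCC[C@@]21C
F4 | step 4 | [(1S)-2-methoxy-3-methyl-1-(4-methylpent-3-en-1-yl)cyclohexa-2,5-dien-1-yl]methanol | OC[C@]1(CCC=C(C)C)C=CCC(C)=C1OC
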